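A small charge of protic impurity, 0.940 mM in this flask, can claim 2.00% of the starting material and, by the candidate steps, none of the reagent, so leave it alone and watch the reagent in the second phase, which must cross into the reaction phase before any target forms.

in all of them: starting material 47 mM

| charge | reagent in the second phase | protic impurity | remark | time | volume of the second phase over the first |
|---|---|---|---|---|---|
| Sunday's | 21 mM | 0.94 mM | run made earlier |  |  |
| Monday's | 32 mM | 0.94 mM | run made earlier |  |  |
| Tuesday's | 42.3 mM | 1.4 mM | run made earlier |  |  |
| flask | 42.3 mM | 0.940 mM |  | 1.5 h | 1.0 |
- Sunday's (time / min: target / %): 20.0: 0; 40.0: 1.0; 50.0: 1.1; 80.0: 2.2; 90.0: 3.4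
- Monday's (time / min: target / %): 8.00: 0; 15.0: 0.2; 25.0: 1.1; 50.0: 2.2; 90.0: 4.0
- Tuesday's (time / min: target / %): 8.00: 0; 15.0: 0; 25.0: 0.7; 50.0: 2.3; 90.0: 4.2

(standard deviation of a reading: 0.5 percentage points)
- percentages count the starting material that a species holds: one side product counts as two
- in the second phase: reagent in the second phase; everything else is in the first
- charges count per volume of the first phase; a concentration in a rate is the amount of a species over the volume of its own phase; every rate counts per litre of the first phase
- candidate steps: reagent in the reaction phase <-> reagent in the second phase; starting material + reagent in the reaction phase -> target; reagent in the reaction phase + target -> over-reacted product; starting material + protic impurity -> quenched substrate; starting material + target -> side product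
- the earlier runs hold the two phases in the same ratio of volumes as the flask asked about
1. amount of target at 1.5 h, in percent of the starting material charged
2. the change that raises the amount of target at 1.5 h, in percent of the starting material charged most ("none" if none brings more than 2 percentage points) (winter / midnight / none)
3. amount of target at 1.5 h, in percent of the starting material charged, after winter

With the curve of reagent in the reaction phase replaced by its mean, and starting material nearly constant (pseudo-first-order in reagent), I expect target at a fixed time to follow the charge. Tuesday's reading at 90.0 min gives 0.993 L mol⁻¹, the charge yield g: target at a fixed time over c(reagent in the second phase). At 50.0 min the runs give 0.524 L mol⁻¹, 0.688 L mol⁻¹ and 0.544 L mol⁻¹; at 90.0 min the last readings of Sunday's and Monday's runs give more than Tuesday's, 1.62 L mol⁻¹ and 1.25 L mol⁻¹, but each reading carries a scatter of 0.5 percentage points, and the one before Sunday's last reads 2.2%, so I take the proportion as a working rule and not as shown. Tuesday's extra impurity shifts my figure by 0.041 points. When you come, I expect: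

flask: g × c(reagent in the second phase) = 4.20%

winter: g × 2 c(reagent in the second phase) = 8.40%

Over-reaction grows with reagent times target, so I take the winter figure as somewhat high; its gain of 4.2 points still clears 2 points, and midnight brings the same charge sooner, so I choose winter.

The forecast gives 4.3% (3.6% to 5%), 4.9% (4% to 6.8%) after winter and none, holding that "Doubling reagent then adds only a few tenths", which parts from my winter figure.

The flask gives 4.36%, 7.79% after winter, and best winter.

    reagent in the reaction phase ⇌ reagent in the second phase, rate k1*([reagent in the reaction phase] - [reagent in the second phase]/K1) per volume of the first phase (partition coefficient = 1.90, kL = 0.0160 min⁻¹)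
    starting material + reagent in the reaction phase → target (k = 0.0820 L mol⁻¹ min⁻¹)
    reagent in the reaction phase + target → over-reacted product (k = 0.250 L mol⁻¹ min⁻¹)
    starting material + protic impurity → quenched substrate (k = 16.0 L mol⁻¹ min⁻¹)
    starting material + target → side product (k = 0.100 L mol⁻¹ min⁻¹)

In the flask, protic impurity fell to 0.129% of its charge by 0.150 h, leaving 2.00% quenched substrate, while reagent in the reaction phase stood at 2.83 mM. It then climbed to 11.1 mM by 1.50 h, as the making of target turned over 5.52%, against 0.419% in the step to over-reacted product and 0.747% in the step to side product. The charge yield of this flask is 1.03 L mol⁻¹. Winter gains 3.4 points, more than midnight's 1.1 points, and its charge yield is 0.921 L mol⁻¹.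

(Readings and results were generated by integration for an exercise, and the scatter is random.)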